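**Retrosynthetic overview**

- The chain is numbered from the carbinol carbon C1 to the ketone carbon C14. The last step frees the C14 ketone from a dioxolane.
- The strategy rests on one feature: the carbinol oxygen, C1, the methylene C2 and the E-trisubstituted alkene C3=C4 (C4 carrying CH3 and C5) are an opened 2-(3-furyl)-2,3-dihydrofuran ring. The key step forms C4–C5 by alkyl migration from copper and C4–CH3 with MeI while the ring O–C4 bond breaks.
- Stannane 6 comes from 3-furaldehyde: allylboration sets C1 (S), hydroboration and oxidative lactonisation close the five-membered O-ring, then enol phosphate and stannylation.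
- Iodide 24 comes from 2,3-dihydrofuran and homoprenyl bromide (the same rearrangement in its parent form gives homogeraniol), then ω-oxidation, C13–C14 bond by dithiane alkylation, dithiane-to-dioxolane exchange and iodination.
- Ring order: the furan is bought; the lactone ring (step 3) becomes the dihydrofuran that is opened in step 15; the dioxolane is made in step 12 and removed in step 16.

Key step: step 15

Remark: the mixed cuprates are assumed to be 1:1:1 lithium alkyl(alkenyl)cuprates made with CuBr·SMe2, and (−)-Ipc2B(allyl) means the reagent derived from (+)-α-pinene.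

**Route**

Step 1
Reactants: 1 3-furaldehyde
Product: 2 (1S)-1-(furan-3-yl)but-3-en-1-ol
Conditions: (−)-Ipc2B(allyl) (1.2 equiv), Et2O, −78 °C; then NaOH, H2O2, 0 °C → rt
Reagents that add atoms: (−)-B-allyldiisopinocampheylborane, C=CCB([C@@H]1C[C@@H]2C[C@H]([C@H]1C)C2(C)C)[C@@H]1C[C@@H]2C[C@H]([C@H]1C)C2(C)C
Why: Brown asymmetric allylboration through a chair six-membered transition state, in which this reagent delivers the allyl group to the Si face of the aldehyde and should set C1 as (S).

Step 2
Reactants: 2 (1S)-1-(furan-3-yl)but-3-en-1-ol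
Product: 3 (1S)-1-(furan-3-yl)butane-1,4-diol
Conditions: 9-BBN (2.5 equiv), THF, 0 °C → rt; then NaOH, H2O2, 0 °C
Reagents that add atoms: hydrogen peroxide, OO
Why: Anti-Markovnikov hydroboration–oxidation of the terminal alkene with a bulky borane that should leave the furan alone and does not touch C1.

Step 3
Reactants: 3 (1S)-1-(furan-3-yl)butane-1,4-diol
Product: 4 (5S)-5-(furan-3-yl)oxolan-2-one
Conditions: TEMPO (cat.), PhI(OAc)2 (2.5 equiv), CH2Cl2, rt
Reagents that add atoms: none
Why: TEMPO/PhI(OAc)2 oxidative lactonisation, in which the primary alcohol is oxidised first, the aldehyde is trapped by the C1 hydroxyl as the lactol and this is oxidised on to the γ-lactone with the C1–O bond intact.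

Step 4
Reactants: 4 (5S)-5-(furan-3-yl)oxolan-2-one
Product: 5 (5S)-5-(furan-3-yl)-4,5-dihydrofuran-2-yl diphenyl phosphate
Conditions: KHMDS, (PhO)2P(O)Cl, HMPA, THF, −78 °C
Reagents that add atoms: diphenyl chlorophosphate, O=P(Cl)(Oc1ccccc1)Oc1ccccc1
Why: O-Phosphorylation of the lactone potassium enolate gives the ketene acetal phosphate, the usual way to make a lactone carbonyl carbon a cross-coupling site, while the C5–H is not acidic enough to react.

Step 5
Reactants: 5 (5S)-5-(furan-3-yl)-4,5-dihydrofuran-2-yl diphenyl phosphate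
Product: 6 trimethyl[(5S)-5-(furan-3-yl)-4,5-dihydrofuran-2-yl]stannane
Conditions: Me3SnSnMe3, Pd(PPh3)4 (5 mol %), LiCl, THF, 65 °C; isolation on basic alumina
Reagents that add atoms: hexamethylditin, C[Sn](C)(C)[Sn](C)(C)C
Why: Palladium-catalysed stannylation of the ketene acetal phosphate (Stille-type coupling with a distannane) by oxidative addition into the C–O bond, transmetalation and reductive elimination, remote from the stereocentre.

Step 6
Reactants: 7 2,3-dihydrofuran; 8 5-bromo-2-methylpent-2-ene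
Product: 14 (3E)-4,8-dimethylnona-3,7-dien-1-ol (homogeraniol), via 5-lithio-2,3-dihydrofuran 9 (not isolated), via (4-methylpent-3-en-1-yl)lithium 10 (not isolated), via (4-methylpent-3-en-1-yl)copper 11 (not isolated), via mixed lithium cuprate 12 (not isolated), via alkenylcopper lithium alkoxide 13 (not isolated)
Conditions: 7, t-BuLi, THF, −78 → 0 °C; 8, t-BuLi (2 equiv), Et2O, −78 °C, then CuBr·SMe2, Me2S, −78 → −40 °C; combine, −78 °C → rt; MeI, 0 °C → rt; H2O
Reagents that add atoms: iodomethane, CI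
Why: This is the copper-mediated 1,2-metallate rearrangement in its documented parent form, in which the homoprenyl group shifts from copper to the lithiated enol-ether carbon with inversion as the ring C–O bond breaks and methylation of the alkenylcopper with retention should give the (E)-alkene.

Step 7
Reactants: 14 (3E)-4,8-dimethylnona-3,7-dien-1-ol
Product: 15 tert-butyl{[(3E)-4,8-dimethylnona-3,7-dien-1-yl]oxy}diphenylsilane
Conditions: TBDPSCl, imidazole, DMF, rt
Reagents that add atoms: tert-butyl(chloro)diphenylsilane, CC(C)(C)[Si](Cl)(c1ccccc1)c1ccccc1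
Why: Standard silylation of a primary alcohol, with TBDPS chosen because it must withstand the lithiated dithiane of step 11 and the trifluoroacetic acid released in step 12.

Step 8
Reactants: 15 tert-butyl{[(3E)-4,8-dimethylnona-3,7-dien-1-yl]oxy}diphenylsilane
Product: 16 (2E,6E)-9-{[tert-butyl(diphenyl)silyl]oxy}-2,6-dimethylnona-2,6-dien-1-ol
Conditions: SeO2 (cat.), t-BuOOH, salicylic acid (cat.), CH2Cl2, rt, stopped at partial conversion
Reagents that add atoms: tert-butyl hydroperoxide, CC(C)(C)OO (net oxygen source; the oxygen is passed on by catalytic selenium dioxide, O=[Se]=O)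
Why: SeO2 allylic oxidation (ene reaction then [2,3]-sigmatropic shift) should attack the (E)-methyl group of the terminal trisubstituted alkene, the most accessible allylic site as in the ω-oxidation of polyprenyl chains, and give the (E)-allylic alcohol that becomes C13.

Step 9
Reactants: 16 (2E,6E)-9-{[tert-butyl(diphenyl)silyl]oxy}-2,6-dimethylnona-2,6-dien-1-ol
Product: 17 {[(3E,7E)-9-bromo-4,8-dimethylnona-3,7-dien-1-yl]oxy}(tert-butyl)diphenylsilane
Conditions: CBr4, PPh3, CH2Cl2, 0 °C; used at once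
Reagents that add atoms: carbon tetrabromide, BrC(Br)(Br)Br
Why: Appel bromination of the primary allylic alcohol by SN2 displacement at the oxyphosphonium salt, which should not transpose the allyl system or change the alkene geometry.

Step 10
Reactants: 18 3-methylbutanal
Product: 19 2-(2-methylpropyl)-1,3-dithiane
Conditions: HS(CH2)3SH, BF3·OEt2 (cat.), CH2Cl2, 0 °C → rt
Reagents that add atoms: propane-1,3-dithiol, SCCCS
Why: Lewis-acid-catalysed thioacetalisation turns the aldehyde carbon into the acyl-anion equivalent for C14.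

Step 11
Reactants: 19 2-(2-methylpropyl)-1,3-dithiane; 17 {[(3E,7E)-9-bromo-4,8-dimethylnona-3,7-dien-1-yl]oxy}(tert-butyl)diphenylsilane
Product: 21 tert-butyl({(3E,7E)-4,8-dimethyl-9-[2-(2-methylpropyl)-1,3-dithian-2-yl]nona-3,7-dien-1-yl}oxy)diphenylsilane, via 2-lithio-2-(2-methylpropyl)-1,3-dithiane 20 (not isolated)
Conditions: 19, n-BuLi, THF, −25 °C; then 17, −78 → −20 °C
Reagents that add atoms: none
Why: Corey–Seebach alkylation, in which the 2-lithiodithiane displaces the primary allylic bromide by SN2 and forms the C13–C14 bond while the silyl ether and the alkenes are inert.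

Step 12
Reactants: 21 tert-butyl({(3E,7E)-4,8-dimethyl-9-[2-(2-methylpropyl)-1,3-dithian-2-yl]nona-3,7-dien-1-yl}oxy)diphenylsilane
Product: 22 tert-butyl({(3E,7E)-4,8-dimethyl-9-[2-(2-methylpropyl)-1,3-dioxolan-2-yl]nona-3,7-dien-1-yl}oxy)diphenylsilane
Conditions: PhI(OCOCF3)2 (1.5 equiv), HOCH2CH2OH, MeCN, rt
Reagents that add atoms: ethane-1,2-diol, OCCO
Why: Hypervalent-iodine dethioacetalisation, in which S-activation gives a thionium ion that is captured by ethylene glycol so that the dithiane is exchanged for the dioxolane without passing through the free β,γ-unsaturated ketone.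

Step 13
Reactants: 22 tert-butyl({(3E,7E)-4,8-dimethyl-9-[2-(2-methylpropyl)-1,3-dioxolan-2-yl]nona-3,7-dien-1-yl}oxy)diphenylsilane
Product: 23 (3E,7E)-4,8-dimethyl-9-[2-(2-methylpropyl)-1,3-dioxolan-2-yl]nona-3,7-dien-1-ol
Conditions: TBAF, THF, rt
Reagents that add atoms: none
Why: Fluoride-driven desilylation, to which the dioxolane and the alkenes are inert.

Step 14
Reactants: 23 (3E,7E)-4,8-dimethyl-9-[2-(2-methylpropyl)-1,3-dioxolan-2-yl]nona-3,7-dien-1-ol
Product: 24 2-[(2E,6E)-9-iodo-2,6-dimethylnona-2,6-dien-1-yl]-2-(2-methylpropyl)-1,3-dioxolane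
Conditions: I2, PPh3, imidazole, CH2Cl2, 0 °C → rt
Reagents that add atoms: iodine, II
Why: Appel-type iodination of the primary alcohol under imidazole buffering, which the acid-labile dioxolane should survive.

Step 15
Reactants: 6 trimethyl[(5S)-5-(furan-3-yl)-4,5-dihydrofuran-2-yl]stannane; 24 2-[(2E,6E)-9-iodo-2,6-dimethylnona-2,6-dien-1-yl]-2-(2-methylpropyl)-1,3-dioxolane
Product: 30 (1S,3E,7E,11E)-1-(furan-3-yl)-4,8,12-trimethyl-13-[2-(2-methylpropyl)-1,3-dioxolan-2-yl]trideca-3,7,11-trien-1-ol, via (S)-dihydrofuranyllithium 25 (not isolated), via alkyllithium 26 (not isolated), via alkylcopper 27 (not isolated), via mixed lithium cuprate 28 (not isolated), via alkenylcopper lithium alkoxide 29 (not isolated)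
Conditions: 24, t-BuLi (2 equiv), Et2O/pentane, −78 °C, brief warming, then CuBr·SMe2, Me2S, −78 → −40 °C; 6, MeLi (1 equiv), THF, −78 °C; combine at −78 °C → rt; MeI, 0 °C → rt; H2O
Reagents that add atoms: iodomethane, CI
Why: Tin–lithium exchange of 6 gives 25, which joins alkylcopper 27 in the ate complex 28; on warming the alkyl group shifts from copper to the enol-ether carbon C4 anti to the ring C–O bond (inversion at the sp2 carbon), the ring oxygen leaves as the C1 alkoxide, and the alkenylcopper 29 is methylated by MeI with retention. The closest known reaction is the copper-mediated 1,2-metallate rearrangement of 5-lithio-2,3-dihydrofurans with homoallylic organocopper reagents and MeI trapping, the operation already run in step 6. No ring closes; the dihydrofuran ring opens at O–C4. No new stereocentre forms: invertive migration plus retentive methylation put C5 trans to C2 (E), and C1 stays (S) because its C–O bond is never broken. The step needs tin–lithium exchange to outrun deprotonation of the furan α-positions, which −78 °C and the fast exchange of an α-alkoxyvinylstannane should secure, and the alkyllithium is converted into its copper compound before it meets the furan so that no strong base is present when the mixture is warmed.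

Step 16
Reactants: 30 (1S,3E,7E,11E)-1-(furan-3-yl)-4,8,12-trimethyl-13-[2-(2-methylpropyl)-1,3-dioxolan-2-yl]trideca-3,7,11-trien-1-ol
Product: 31 (6E,10E,14E,17S)-17-(furan-3-yl)-17-hydroxy-2,6,10,14-tetramethylheptadeca-6,10,14-trien-4-one (target)
Conditions: PPTS (cat.), acetone/H2O (10:1), rt → 40 °C
Reagents that add atoms: water, O
Why: Mild acid-catalysed acetal hydrolysis via the oxocarbenium ion frees the C14 ketone under conditions weak enough that the C11=C12 alkene should not move into conjugation and the 3-furyl carbinol should not ionise.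

**Compound list**

1 | 3-furaldehyde | O=Cc1ccoc1 | starting material
2 | (1S)-1-(furan-3-yl)but-3-en-1-ol | C=CC[C@H](O)c1ccoc1 | intermediate
3 | (1S)-1-(furan-3-yl)butane-1,4-diol | OCCC[C@H](O)c1ccoc1 | intermediate
4 | (5S)-5-(furan-3-yl)oxolan-2-one | O=C1CC[C@H](O1)c1ccoc1 | intermediate
5 | (5S)-5-(furan-3-yl)-4,5-dihydrofuran-2-yl diphenyl phosphate | O=P(Oc1ccccc1)(Oc1ccccc1)OC1=CC[C@H](O1)c1ccoc1 | intermediate
6 | trimethyl[(5S)-5-(furan-3-yl)-4,5-dihydrofuran-2-yl]stannane | C[Sn](C)(C)C1=CC[C@H](O1)c1ccoc1 | intermediate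
7 | 2,3-dihydrofuran | C1=COCC1 | starting material
8 | 5-bromo-2-methylpent-2-ene | CC(C)=CCCBr | starting material
9 | 5-lithio-2,3-dihydrofuran | [Li]C1=CCCO1 | intermediate
10 | (4-methylpent-3-en-1-yl)lithium | CC(C)=CCC[Li] | intermediate
11 | (4-methylpent-3-en-1-yl)copper | CC(C)=CCC[Cu] | intermediate
12 | lithium (4,5-dihydrofuran-2-yl)(4-methylpent-3-en-1-yl)cuprate | [Li+].CC(C)=CCC[Cu-]C1=CCCO1 | intermediate
13 | lithium (3Z)-4-cuprio-8-methylnona-3,7-dien-1-olate | [Li+].[O-]CC/C=C(\[Cu])CCC=C(C)C | intermediate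
14 | (3E)-4,8-dimethylnona-3,7-dien-1-ol | OCC/C=C(\C)CCC=C(C)C | intermediate
15 | tert-butyl{[(3E)-4,8-dimethylnona-3,7-dien-1-yl]oxy}diphenylsilane | CC(C)=CCC/C(C)=C/CCO[Si](c1ccccc1)(c1ccccc1)C(C)(C)C | intermediate
16 | (2E,6E)-9-{[tert-butyl(diphenyl)silyl]oxy}-2,6-dimethylnona-2,6-dien-1-ol | OC/C(C)=C/CC/C(C)=C/CCO[Si](c1ccccc1)(c1ccccc1)C(C)(C)C | intermediate
17 | {[(3E,7E)-9-bromo-4,8-dimethylnona-3,7-dien-1-yl]oxy}(tert-butyl)diphenylsilane | BrC/C(C)=C/CC/C(C)=C/CCO[Si](c1ccccc1)(c1ccccc1)C(C)(C)C | intermediate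
18 | 3-methylbutanal | CC(C)CC=O | starting material
19 | 2-(2-methylpropyl)-1,3-dithiane | CC(C)CC1SCCCS1 | intermediate
20 | 2-lithio-2-(2-methylpropyl)-1,3-dithiane | [Li]C1(CC(C)C)SCCCS1 | intermediate
21 | tert-butyl({(3E,7E)-4,8-dimethyl-9-[2-(2-methylpropyl)-1,3-dithian-2-yl]nona-3,7-dien-1-yl}oxy)diphenylsilane | CC(C)CC1(SCCCS1)C/C(C)=C/CC/C(C)=C/CCO[Si](c1ccccc1)(c1ccccc1)C(C)(C)C | intermediate
22 | tert-butyl({(3E,7E)-4,8-dimethyl-9-[2-(2-methylpropyl)-1,3-dioxolan-2-yl]nona-3,7-dien-1-yl}oxy)diphenylsilane | CC(C)CC1(OCCO1)C/C(C)=C/CC/C(C)=C/CCO[Si](c1ccccc1)(c1ccccc1)C(C)(C)C | intermediate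
23 | (3E,7E)-4,8-dimethyl-9-[2-(2-methylpropyl)-1,3-dioxolan-2-yl]nona-3,7-dien-1-ol | CC(C)CC1(OCCO1)C/C(C)=C/CC/C(C)=C/CCO | intermediate
24 | 2-[(2E,6E)-9-iodo-2,6-dimethylnona-2,6-dien-1-yl]-2-(2-methylpropyl)-1,3-dioxolane | CC(C)CC1(OCCO1)C/C(C)=C/CC/C(C)=C/CCI | intermediate
25 | [(5S)-5-(furan-3-yl)-4,5-dihydrofuran-2-yl]lithium | [Li]C1=CC[C@H](O1)c1ccoc1 | intermediate
26 | {(3E,7E)-4,8-dimethyl-9-[2-(2-methylpropyl)-1,3-dioxolan-2-yl]nona-3,7-dien-1-yl}lithium | CC(C)CC1(OCCO1)C/C(C)=C/CC/C(C)=C/CC[Li] | intermediate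
27 | {(3E,7E)-4,8-dimethyl-9-[2-(2-methylpropyl)-1,3-dioxolan-2-yl]nona-3,7-dien-1-yl}copper | CC(C)CC1(OCCO1)C/C(C)=C/CC/C(C)=C/CC[Cu] | intermediate
28 | lithium [(5S)-5-(furan-3-yl)-4,5-dihydrofuran-2-yl]{(3E,7E)-4,8-dimethyl-9-[2-(2-methylpropyl)-1,3-dioxolan-2-yl]nona-3,7-dien-1-yl}cuprate | [Li+].CC(C)CC1(OCCO1)C/C(C)=C/CC/C(C)=C/CC[Cu-]C1=CC[C@H](O1)c1ccoc1 | intermediate
29 | lithium (1S,3Z,7E,11E)-4-cuprio-1-(furan-3-yl)-8,12-dimethyl-13-[2-(2-methylpropyl)-1,3-dioxolan-2-yl]trideca-3,7,11-trien-1-olate | [Li+].[O-][C@H](c1ccoc1)C/C=C(\[Cu])CC/C=C(\C)CC/C=C(\C)CC1(CC(C)C)OCCO1 | intermediate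
30 | (1S,3E,7E,11E)-1-(furan-3-yl)-4,8,12-trimethyl-13-[2-(2-methylpropyl)-1,3-dioxolan-2-yl]trideca-3,7,11-trien-1-ol | O[C@H](c1ccoc1)C/C=C(\C)CC/C=C(\C)CC/C=C(\C)CC1(CC(C)C)OCCO1 | intermediate
31 | (6E,10E,14E,17S)-17-(furan-3-yl)-17-hydroxy-2,6,10,14-tetramethylheptadeca-6,10,14-trien-4-one | C/C(=C\CC/C(C)=C/C[C@H](O)c1ccoc1)CC/C=C(\C)CC(=O)CC(C)C | target

**Step count**

Total: 16 steps. Longest linear sequence: 10 steps (6, 7, 8, 9, 11, 12, 13, 14, 15, 16). The stannane branch is 5 steps before the key step.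

**Three steps most likely to fail**

Step 15. After tin–lithium exchange the lithium may move to a furan α-position, or the ate complex carrying the 2-(3-furyl) group may be protonated or couple instead of rearranging. The fallback brings the furan in after the alkene is built and sets C1 by reagent control. It sets out from iodide 24: its alkylcopper 27 is joined to the parent 5-lithio-2,3-dihydrofuran 9 (made by direct deprotonation as in step 6, safe when no furan is present) to give the mixed lithium cuprate F1. Warming should give the alkenylcopper lithium alkoxide F2, and MeI the primary homoallylic alcohol F3 with the same E-C3=C4 alkene. Dess–Martin periodinane (NaHCO3, CH2Cl2) would give the β,γ-unsaturated aldehyde F4, which is treated at once with 3-furyllithium (3-bromofuran, n-BuLi, THF, −78 °C) to give the racemic furyl carbinol F5. MnO2 would oxidise it to the 3-furyl ketone F6, and CBS reduction with the (R)-oxazaborolidine and BH3·SMe2 should give the (S)-alcohol 30, where the route is rejoined.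

Step 4. The five-membered ketene acetal phosphate may hydrolyse or decompose on isolation, and competing C-phosphorylation of the enolate is possible. The fallback replaces the phosphate by a sulfone and also bypasses step 5. It sets out from lactone 4: DIBAL-H (CH2Cl2, −78 °C) gives the lactol F7, and benzenesulfinic acid with CaCl2 gives the anomeric sulfone F8. n-BuLi (THF, −78 °C) forms the α-sulfonyl carbanion F9, Bu3SnCl gives the α-stannyl sulfone F10, and warming with Hünig's base expels benzenesulfinate to give the tributylstannyl dihydrofuran F11. Tin–lithium exchange with n-BuLi (THF, −78 °C) then gives the lithio compound 25 inside step 15, where the route is rejoined.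

Step 12. The iodine(III) reagent may attack the trisubstituted alkenes, or the thionium or oxocarbenium ion may lose a proton at C13 and draw the C11=C12 alkene into conjugation. The fallback separates unmasking and protection and avoids an oxidant. It sets out from dithiane 21: MeI and CaCO3 in aqueous MeCN should give the free β,γ-unsaturated ketone F12 by S-alkylative hydrolysis. 1,2-Bis(trimethylsilyloxy)ethane with catalytic TMSOTf (CH2Cl2, −78 °C) then converts it into dioxolane 22, where the route is rejoined.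

**Further compounds**

F1 | step 15 | lithium (4,5-dihydrofuran-2-yl){(3E,7E)-4,8-dimethyl-9-[2-(2-methylpropyl)-1,3-dioxolan-2-yl]nona-3,7-dien-1-yl}cuprate | [Li+].CC(C)CC1(OCCO1)C/C(C)=C/CC/C(C)=C/CC[Cu-]C1=CCCO1
F2 | step 15 | lithium (3Z,7E,11E)-4-cuprio-8,12-dimethyl-13-[2-(2-methylpropyl)-1,3-dioxolan-2-yl]trideca-3,7,11-trien-1-olate | [Li+].[O-]CC/C=C(\[Cu])CC/C=C(\C)CC/C=C(\C)CC1(CC(C)C)OCCO1
F3 | step 15 | (3E,7E,11E)-4,8,12-trimethyl-13-[2-(2-methylpropyl)-1,3-dioxolan-2-yl]trideca-3,7,11-trien-1-ol | OCC/C=C(\C)CC/C=C(\C)CC/C=C(\C)CC1(CC(C)C)OCCO1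
F4 | step 15 | (3E,7E,11E)-4,8,12-trimethyl-13-[2-(2-methylpropyl)-1,3-dioxolan-2-yl]trideca-3,7,11-trienal | O=CC/C=C(\C)CC/C=C(\C)CC/C=C(\C)CC1(CC(C)C)OCCO1
F5 | step 15 | rac-(3E,7E,11E)-1-(furan-3-yl)-4,8,12-trimethyl-13-[2-(2-methylpropyl)-1,3-dioxolan-2-yl]trideca-3,7,11-trien-1-ol | OC(c1ccoc1)C/C=C(\C)CC/C=C(\C)CC/C=C(\C)CC1(CC(C)C)OCCO1
F6 | step 15 | (3E,7E,11E)-1-(furan-3-yl)-4,8,12-trimethyl-13-[2-(2-methylpropyl)-1,3-dioxolan-2-yl]trideca-3,7,11-trien-1-one | O=C(c1ccoc1)C/C=C(\C)CC/C=C(\C)CC/C=C(\C)CC1(CC(C)C)OCCO1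
F7 | step 4 | (5S)-5-(furan-3-yl)oxolan-2-ol (anomers) | OC1CC[C@H](O1)c1ccoc1
F8 | step 4 | (5S)-2-(benzenesulfonyl)-5-(furan-3-yl)oxolane (anomers) | O=S(=O)(c1ccccc1)C1CC[C@H](O1)c1ccoc1
F9 | step 4 | [(5S)-2-(benzenesulfonyl)-5-(furan-3-yl)oxolan-2-yl]lithium | [Li]C1(CC[C@H](O1)c1ccoc1)S(=O)(=O)c1ccccc1
F10 | step 4 | [(5S)-2-(benzenesulfonyl)-5-(furan-3-yl)oxolan-2-yl]tributylstannane | CCCC[Sn](CCCC)(CCCC)C1(CC[C@H](O1)c1ccoc1)S(=O)(=O)c1ccccc1
F11 | step 4 | tributyl[(5S)-5-(furan-3-yl)-4,5-dihydrofuran-2-yl]stannane | CCCC[Sn](CCCC)(CCCC)C1=CC[C@H](O1)c1ccoc1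
F12 | step 12 | (6E,10E)-13-{[tert-butyl(diphenyl)silyl]oxy}-2,6,10-trimethyltrideca-6,10-dien-4-one | CC(C)CC(=O)C/C(C)=C/CC/C(C)=C/CCO[Si](c1ccccc1)(c1ccccc1)C(C)(C)C
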